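The numbering used is: flavanone rings A/C unprimed, catechol ring B primed, flavone rings D/E/F double-primed.

**Plan**
- Enabling feature: the biaryl bond C5'–C8'' lies ortho to O4' on ring B and, on ring D, between oxygenated C7'' and C8a'', whose oxygen becomes O1''. O4' and the future O1'' can therefore be tied together through one CH2 group.
- Retrosynthetic cuts, in order: the seven O–benzyl bonds; O1–C2 and the Cα=Cβ bond of ring C (oxa-Michael, Knoevenagel); O1''–C2'' and C3''=Cβ of ring E (oxidative chalcone closure, Claisen–Schmidt); the C5'–C8'' bond (C–H arylation); the OCH2O bridge (etherification).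
- Forward: bridge, then biaryl bond with a temporary seven-membered dioxepine ring, bridge removal, ring E, CO2Me turned into CHO, ring C, global debenzylation.
- Stereochemistry: the only stereocentre, C2 (S), is set by a bifunctional cinchona thiourea in the oxa-Michael closure of an ester-activated chalcone; the biaryl axis is not a stereo-element of the target.
- The one-carbon substituent of ring B is carried as a methyl ester, inert to carbonate at 110 °C and to methanolic HCl, where a para-oxygenated benzylic ether would ionise.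

Key step: step 5

Remark: the quinidine-derived thiourea is taken to be the pseudo-enantiomer that gives the (2S) flavanone; if a model chalcone showed the opposite sense, the quinine-derived catalyst would replace it without other change.

**Route**

Step 1
Reactants: 1 2,4,6-trihydroxyacetophenone
Product: 2 1-[2,4-bis(benzyloxy)-6-hydroxyphenyl]ethan-1-one
Conditions: BnBr (2.1 equiv), K2CO3, DMF, rt
Reagents that add atoms: benzyl bromide, BrCc1ccccc1
Why: Williamson etherification should stop at the dibenzyl ether, because the last hydroxyl is hydrogen-bonded to the acetyl carbonyl and is far less nucleophilic.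

Step 2
Reactants: 3 methyl 3-bromo-4,5-dihydroxybenzoate
Product: 4 methyl 3-bromo-5-hydroxy-4-[(methylsulfanyl)methoxy]benzoate
Conditions: MeSCH2Cl (1.1 equiv), NaHCO3, NaI (cat.), DMF, 40 °C
Reagents that add atoms: chloromethyl methyl sulfide, CSCCl
Why: Williamson etherification under hydrogen carbonate forms only the monoanion of the more acidic 4-hydroxyl (para to the ester, ortho to bromine), so the iodide-activated chloride should alkylate that oxygen, as in the known 4-O-selective alkylations of 3,4-dihydroxybenzaldehydes and 3,4-dihydroxybenzoates.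

Step 3
Reactants: 4 methyl 3-bromo-5-hydroxy-4-[(methylsulfanyl)methoxy]benzoate
Product: 5 methyl 3-(benzyloxy)-5-bromo-4-[(methylsulfanyl)methoxy]benzoate
Conditions: BnBr (1.05 equiv), K2CO3, DMF, rt
Reagents that add atoms: benzyl bromide, BrCc1ccccc1
Why: Williamson etherification of the remaining phenol is far faster than S-alkylation of the O,S-acetal sulfur.

Step 4
Reactants: 5 methyl 3-(benzyloxy)-5-bromo-4-[(methylsulfanyl)methoxy]benzoate; 2 1-[2,4-bis(benzyloxy)-6-hydroxyphenyl]ethan-1-one
Product: 7 methyl 4-{[2-acetyl-3,5-bis(benzyloxy)phenoxy]methoxy}-3-(benzyloxy)-5-bromobenzoate, via chloromethyl ether 6 (not isolated)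
Conditions: SO2Cl2, CH2Cl2, 0 °C, then evaporation; sodium salt of 2 (NaH, DMF), 0 °C to rt
Reagents that add atoms: none
Why: Sulfuryl chloride turns aryl methylthiomethyl ethers into aryl chloromethyl ethers (chlorosulfonium formation and Pummerer-type fragmentation, carried out on the ester- and bromine-deactivated ring B so that neither ring nor ketone chlorination competes), and this MOM-chloride-like electrophile should O-alkylate the sodium phenoxide of 2 in a Williamson-type etherification to give the mixed formaldehyde diaryl acetal.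

Step 5
Reactants: 7 methyl 4-{[2-acetyl-3,5-bis(benzyloxy)phenoxy]methoxy}-3-(benzyloxy)-5-bromobenzoate
Product: 8 methyl 8-acetyl-4,9,11-tris(benzyloxy)-6H-dibenzo[d,f][1,3]dioxepine-2-carboxylate
Conditions: Pd(OAc)2 (10 mol %), PCy3·HBF4 (20 mol %), K2CO3 (2 equiv), PivOH (30 mol %), DMA, 110 °C
Reagents that add atoms: none
Why: Zerovalent palladium, formed in the flask from Pd(OAc)2 and PCy3, should insert into the C5'–Br bond of ring B, and the resulting divalent arylpalladium pivalate should cleave the one ring D C–H bond within reach by carboxylate-assisted concerted metalation–deprotonation before reductive elimination forges the C5'–C8'' bond. The closest known reaction type is the intramolecular direct arylation of aryl bromides under Pd(OAc)2/PCy3/K2CO3/PivOH, established for five- to seven-membered rings and for two phenols joined through a one-atom bridge. The dibenzo[d,f][1,3]dioxepine closes as a seven-membered ring by C(sp2)–C(sp2) reductive elimination from an eight-membered palladacycle, the short O–CH2–O link holding the two arenes face to face and paying the entropic cost that an intermolecular coupling at this doubly ortho-oxygenated carbon would have to bear. No stereocentre is created, and the biaryl axis, locked only while the bridge is in place, needs no control because it is not a stereo-element of the target. The step needs site selectivity on ring D (future C8'' and not C6''): the bridge starts from the oxygen that becomes O1'', the other carbon ortho to that oxygen carries the acetyl group, and the C–H between the bridge oxygen and a benzyloxy group is both the only one the tether reaches and the most acidic one, while the bromine fixes C5' on ring B. The ester para to O4' makes the bromide more electron-poor for oxidative addition and should survive carbonate in dry DMA.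

Step 6
Reactants: 8 methyl 8-acetyl-4,9,11-tris(benzyloxy)-6H-dibenzo[d,f][1,3]dioxepine-2-carboxylate
Product: 9 methyl 3-[3-acetyl-4,6-bis(benzyloxy)-2-hydroxyphenyl]-5-(benzyloxy)-4-hydroxybenzoate
Conditions: HCl (ca. 1.25 M in MeOH), THF, 50 °C
Reagents that add atoms: none
Why: Acid-catalysed acetal exchange with methanol should open the bridge: loss of the 2-acetylphenol, which the carbonyl stabilises by hydrogen bonding, gives an aryloxymethyl cation that methanol traps as an aryl methoxymethyl ether, itself cleaved under the same conditions as in a routine MOM removal, while the benzyl ethers persist and the methyl ester can only exchange with itself.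

Step 7
Reactants: 9 methyl 3-[3-acetyl-4,6-bis(benzyloxy)-2-hydroxyphenyl]-5-(benzyloxy)-4-hydroxybenzoate
Product: 10 methyl 3-[3-acetyl-4,6-bis(benzyloxy)-2-hydroxyphenyl]-4,5-bis(benzyloxy)benzoate
Conditions: BnBr (1.05 equiv), K2CO3, DMF, 0 °C to rt
Reagents that add atoms: benzyl bromide, BrCc1ccccc1
Why: Williamson etherification should select the 4'-hydroxyl, the more acidic and non-chelated phenol, and leave the ring D hydroxyl, held in a hydrogen bond to the acetyl group, free for ring E.

Step 8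
Reactants: 10 methyl 3-[3-acetyl-4,6-bis(benzyloxy)-2-hydroxyphenyl]-4,5-bis(benzyloxy)benzoate; 11 4-(benzyloxy)benzaldehyde
Product: 12 3-{4,6-bis(benzyloxy)-3-[(2E)-3-(4-benzyloxyphenyl)prop-2-enoyl]-2-hydroxyphenyl}-4,5-bis(benzyloxy)benzoic acid
Conditions: KOH (aq., excess), MeOH/THF, rt then 45 °C; aq. HCl
Reagents that add atoms: potassium hydroxide, [K+].[OH-]
Why: Claisen–Schmidt condensation of the methyl ketone with the non-enolisable aldehyde gives the (E)-2'-hydroxychalcone, and the same aqueous KOH saponifies the methyl ester, which is wanted because the acid is the handle for the later reduction.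

Step 9
Reactants: 12 3-{4,6-bis(benzyloxy)-3-[(2E)-3-(4-benzyloxyphenyl)prop-2-enoyl]-2-hydroxyphenyl}-4,5-bis(benzyloxy)benzoic acid
Product: 13 3-{5,7-bis(benzyloxy)-2-[4-(benzyloxy)phenyl]-4-oxo-4H-chromen-8-yl}-4,5-bis(benzyloxy)benzoic acid
Conditions: I2 (10 mol %), DMSO, 120 °C
Reagents that add atoms: none
Why: Iodine-catalysed oxidative cyclisation of a 2'-hydroxychalcone in DMSO (oxa-Michael closure, α-iodination and loss of HI, DMSO reoxidising the iodide) is the standard flavone synthesis, and since the only free phenol is the one ortho to the enone, ring E can close only to the 8-aryl flavone.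

Step 10
Reactants: 13 3-{5,7-bis(benzyloxy)-2-[4-(benzyloxy)phenyl]-4-oxo-4H-chromen-8-yl}-4,5-bis(benzyloxy)benzoic acid
Product: 15 5,7-bis(benzyloxy)-8-[2,3-bis(benzyloxy)-5-(hydroxymethyl)phenyl]-2-[4-(benzyloxy)phenyl]-4H-chromen-4-one, via N-acylimidazole 14 (not isolated)
Conditions: CDI, THF, rt; then NaBH4, H2O, 0 °C
Reagents that add atoms: none
Why: Activation as the N-acylimidazole followed by borohydride reduction is a known chemoselective acid-to-alcohol reduction, and the flavone carbonyl, a vinylogous ester, should not react at 0 °C.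

Step 11
Reactants: 15 5,7-bis(benzyloxy)-8-[2,3-bis(benzyloxy)-5-(hydroxymethyl)phenyl]-2-[4-(benzyloxy)phenyl]-4H-chromen-4-one
Product: 16 3-{5,7-bis(benzyloxy)-2-[4-(benzyloxy)phenyl]-4-oxo-4H-chromen-8-yl}-4,5-bis(benzyloxy)benzaldehyde
Conditions: Dess–Martin periodinane, CH2Cl2, rt
Reagents that add atoms: none
Why: Dess–Martin oxidation of a benzylic alcohol stops at the aldehyde and leaves flavone and benzyl ethers untouched.

Step 12
Reactants: 2 1-[2,4-bis(benzyloxy)-6-hydroxyphenyl]ethan-1-one
Product: 17 tert-butyl 3-[2,4-bis(benzyloxy)-6-hydroxyphenyl]-3-oxopropanoate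
Conditions: LiN(SiMe3)2 (3.2 equiv), THF, −78 °C; Boc2O, −78 to 0 °C; AcOH quench
Reagents that add atoms: di-tert-butyl dicarbonate, CC(C)(C)OC(=O)OC(=O)OC(C)(C)C
Why: Claisen-type C-acylation of the dilithiated phenoxide–enolate with Boc2O should give the tert-butyl β-ketoester (an O-Boc phenoxide formed first would reach the same product by Baker–Venkataraman-type acyl transfer under the excess base), the bulky ester resisting lactonisation to a coumarin.

Step 13
Reactants: 16 3-{5,7-bis(benzyloxy)-2-[4-(benzyloxy)phenyl]-4-oxo-4H-chromen-8-yl}-4,5-bis(benzyloxy)benzaldehyde; 17 tert-butyl 3-[2,4-bis(benzyloxy)-6-hydroxyphenyl]-3-oxopropanoate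
Product: 18 tert-butyl 2-[2,4-bis(benzyloxy)-6-hydroxybenzoyl]-3-(3-{5,7-bis(benzyloxy)-2-[4-(benzyloxy)phenyl]-4-oxo-4H-chromen-8-yl}-4,5-bis(benzyloxy)phenyl)prop-2-enoate (alkene isomers, used as formed)
Conditions: piperidine (20 mol %), AcOH (20 mol %), 4 Å molecular sieves, toluene, 50 °C
Reagents that add atoms: none
Why: Knoevenagel condensation of the β-ketoester with the unhindered aromatic aldehyde under piperidinium acetate with removal of water gives the alkylidene β-ketoester, the ester-activated chalcone that a bifunctional catalyst can grip at two carbonyl groups.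

Step 14
Reactants: 18 tert-butyl 2-[2,4-bis(benzyloxy)-6-hydroxybenzoyl]-3-(3-{5,7-bis(benzyloxy)-2-[4-(benzyloxy)phenyl]-4-oxo-4H-chromen-8-yl}-4,5-bis(benzyloxy)phenyl)prop-2-enoate
Product: 20 (2S)-5,7-bis(benzyloxy)-2-(3-{5,7-bis(benzyloxy)-2-[4-(benzyloxy)phenyl]-4-oxo-4H-chromen-8-yl}-4,5-bis(benzyloxy)phenyl)-2,3-dihydro-4H-chromen-4-one, via tert-butyl flavanone-3-carboxylate 19 (not isolated)
Conditions: 1-[3,5-bis(trifluoromethyl)phenyl]-3-(9-deoxy-epi-quinidin-9-yl)thiourea (10 mol %), toluene, −25 °C; then TsOH·H2O, 80 °C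
Reagents that add atoms: none
Why: In this organocatalysed intramolecular oxa-Michael addition the thiourea binds the β-dicarbonyl while the quinuclidine nitrogen deprotonates the phenol and delivers it to one face of the alkylidene, so the catalyst sets C2 as S, and acid then cleaves the tert-butyl ester with decarboxylation, which erases C3 and leaves the flavanone.

Step 15
Reactants: 20 (2S)-5,7-bis(benzyloxy)-2-(3-{5,7-bis(benzyloxy)-2-[4-(benzyloxy)phenyl]-4-oxo-4H-chromen-8-yl}-4,5-bis(benzyloxy)phenyl)-2,3-dihydro-4H-chromen-4-one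
Product: 21 (2S)-2-{3-[5,7-dihydroxy-2-(4-hydroxyphenyl)-4-oxo-4H-chromen-8-yl]-4,5-dihydroxyphenyl}-5,7-dihydroxy-2,3-dihydro-4H-chromen-4-one (CNP0204144.1)
Conditions: H2 (1 atm), Pd/C, THF/MeOH, rt
Reagents that add atoms: none
Why: Hydrogenolysis of the seven benzyl aryl ethers over Pd/C under neutral conditions at room temperature should free all phenols without reducing the flavone double bond or the aryl ketones and without opening the flavanone, so C2 keeps its configuration.

**Compound list**

1 | 2,4,6-trihydroxyacetophenone | CC(=O)c1c(O)cc(O)cc1O | starting material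
2 | 1-[2,4-bis(benzyloxy)-6-hydroxyphenyl]ethan-1-one | CC(=O)c1c(O)cc(OCc2ccccc2)cc1OCc1ccccc1 | intermediate
3 | methyl 3-bromo-4,5-dihydroxybenzoate | COC(=O)c1cc(O)c(O)c(Br)c1 | starting material
4 | methyl 3-bromo-5-hydroxy-4-[(methylsulfanyl)methoxy]benzoate | COC(=O)c1cc(O)c(OCSC)c(Br)c1 | intermediate
5 | methyl 3-(benzyloxy)-5-bromo-4-[(methylsulfanyl)methoxy]benzoate | COC(=O)c1cc(OCc2ccccc2)c(OCSC)c(Br)c1 | intermediate
6 | methyl 3-(benzyloxy)-5-bromo-4-(chloromethoxy)benzoate (not isolated) | COC(=O)c1cc(OCc2ccccc2)c(OCCl)c(Br)c1 | intermediate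
7 | methyl 4-{[2-acetyl-3,5-bis(benzyloxy)phenoxy]methoxy}-3-(benzyloxy)-5-bromobenzoate (OCH2O-tethered bromide) | CC(=O)c1c(OCc2ccccc2)cc(OCc2ccccc2)cc1OCOc1c(Br)cc(C(=O)OC)cc1OCc1ccccc1 | intermediate
8 | methyl 8-acetyl-4,9,11-tris(benzyloxy)-6H-dibenzo[d,f][1,3]dioxepine-2-carboxylate (bridged biaryl) | CC(=O)c1c(OCc2ccccc2)cc(OCc2ccccc2)c2c1OCOc1c-2cc(C(=O)OC)cc1OCc1ccccc1 | intermediate
9 | methyl 3-[3-acetyl-4,6-bis(benzyloxy)-2-hydroxyphenyl]-5-(benzyloxy)-4-hydroxybenzoate | CC(=O)c1c(OCc2ccccc2)cc(OCc2ccccc2)c(-c2cc(C(=O)OC)cc(OCc3ccccc3)c2O)c1O | intermediate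
10 | methyl 3-[3-acetyl-4,6-bis(benzyloxy)-2-hydroxyphenyl]-4,5-bis(benzyloxy)benzoate | CC(=O)c1c(OCc2ccccc2)cc(OCc2ccccc2)c(-c2cc(C(=O)OC)cc(OCc3ccccc3)c2OCc2ccccc2)c1O | intermediate
11 | 4-(benzyloxy)benzaldehyde | O=Cc1ccc(OCc2ccccc2)cc1 | starting material
12 | 3-{4,6-bis(benzyloxy)-3-[(2E)-3-(4-benzyloxyphenyl)prop-2-enoyl]-2-hydroxyphenyl}-4,5-bis(benzyloxy)benzoic acid | O=C(/C=C/c1ccc(OCc2ccccc2)cc1)c1c(OCc2ccccc2)cc(OCc2ccccc2)c(-c2cc(C(=O)O)cc(OCc3ccccc3)c2OCc2ccccc2)c1O | intermediate
13 | 3-{5,7-bis(benzyloxy)-2-[4-(benzyloxy)phenyl]-4-oxo-4H-chromen-8-yl}-4,5-bis(benzyloxy)benzoic acid | O=C(O)c1cc(OCc2ccccc2)c(OCc2ccccc2)c(c1)-c1c(OCc2ccccc2)cc(OCc2ccccc2)c2c(=O)cc(-c3ccc(OCc4ccccc4)cc3)oc12 | intermediate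
14 | N-acylimidazole of acid 13 (not isolated) | O=C(n1ccnc1)c1cc(OCc2ccccc2)c(OCc2ccccc2)c(c1)-c1c(OCc2ccccc2)cc(OCc2ccccc2)c2c(=O)cc(-c3ccc(OCc4ccccc4)cc3)oc12 | intermediate
15 | 5,7-bis(benzyloxy)-8-[2,3-bis(benzyloxy)-5-(hydroxymethyl)phenyl]-2-[4-(benzyloxy)phenyl]-4H-chromen-4-one | OCc1cc(OCc2ccccc2)c(OCc2ccccc2)c(c1)-c1c(OCc2ccccc2)cc(OCc2ccccc2)c2c(=O)cc(-c3ccc(OCc4ccccc4)cc3)oc12 | intermediate
16 | 3-{5,7-bis(benzyloxy)-2-[4-(benzyloxy)phenyl]-4-oxo-4H-chromen-8-yl}-4,5-bis(benzyloxy)benzaldehyde | O=Cc1cc(OCc2ccccc2)c(OCc2ccccc2)c(c1)-c1c(OCc2ccccc2)cc(OCc2ccccc2)c2c(=O)cc(-c3ccc(OCc4ccccc4)cc3)oc12 | intermediate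
17 | tert-butyl 3-[2,4-bis(benzyloxy)-6-hydroxyphenyl]-3-oxopropanoate | CC(C)(C)OC(=O)CC(=O)c1c(O)cc(OCc2ccccc2)cc1OCc1ccccc1 | intermediate
18 | tert-butyl 2-[2,4-bis(benzyloxy)-6-hydroxybenzoyl]-3-(3-{5,7-bis(benzyloxy)-2-[4-(benzyloxy)phenyl]-4-oxo-4H-chromen-8-yl}-4,5-bis(benzyloxy)phenyl)prop-2-enoate (alkene isomers) | CC(C)(C)OC(=O)C(=Cc1cc(OCc2ccccc2)c(OCc2ccccc2)c(c1)-c1c(OCc2ccccc2)cc(OCc2ccccc2)c2c(=O)cc(-c3ccc(OCc4ccccc4)cc3)oc12)C(=O)c1c(O)cc(OCc2ccccc2)cc1OCc1ccccc1 | intermediate
19 | tert-butyl (2S)-5,7-bis(benzyloxy)-2-(3-{5,7-bis(benzyloxy)-2-[4-(benzyloxy)phenyl]-4-oxo-4H-chromen-8-yl}-4,5-bis(benzyloxy)phenyl)-4-oxo-3,4-dihydro-2H-chromene-3-carboxylate (C3 epimers and enol, not isolated) | O=C1C(C(=O)OC(C)(C)C)[C@@H](c2cc(OCc3ccccc3)c(OCc3ccccc3)c(-c3c(OCc4ccccc4)cc(OCc4ccccc4)c4c(=O)cc(-c5ccc(OCc6ccccc6)cc5)oc34)c2)Oc2cc(OCc3ccccc3)cc(OCc3ccccc3)c21 | intermediate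
20 | (2S)-5,7-bis(benzyloxy)-2-(3-{5,7-bis(benzyloxy)-2-[4-(benzyloxy)phenyl]-4-oxo-4H-chromen-8-yl}-4,5-bis(benzyloxy)phenyl)-2,3-dihydro-4H-chromen-4-one | O=C1C[C@@H](c2cc(OCc3ccccc3)c(OCc3ccccc3)c(-c3c(OCc4ccccc4)cc(OCc4ccccc4)c4c(=O)cc(-c5ccc(OCc6ccccc6)cc5)oc34)c2)Oc2cc(OCc3ccccc3)cc(OCc3ccccc3)c21 | intermediate
21 | (2S)-2-{3-[5,7-dihydroxy-2-(4-hydroxyphenyl)-4-oxo-4H-chromen-8-yl]-4,5-dihydroxyphenyl}-5,7-dihydroxy-2,3-dihydro-4H-chromen-4-one (CNP0204144.1) | O=C1C[C@@H](c2cc(O)c(O)c(-c3c(O)cc(O)c4c(=O)cc(-c5ccc(O)cc5)oc34)c2)Oc2cc(O)cc(O)c21 | target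

**Count and risks**

Total steps: 15. Longest linear sequence: 13 steps (from 3 through steps 2 to 11 and 13 to 15; steps 1 and 12 are side branches).

The three steps most likely to fail:

1. Step 5. Oxidative addition may be followed by protodebromination instead of ring closure, because the C–H bond to be cleaved is flanked by two oxygen substituents and the seven-membered closure is slow. The fallback activates both carbons and couples them reductively across the same bridge; it sets out from 2 and 6 and returns at 8. Phenol 2 is iodinated ortho to its free hydroxyl (benzyltrimethylammonium dichloroiodate, CaCO3, CH2Cl2/MeOH) to give 1-[4,6-bis(benzyloxy)-2-hydroxy-3-iodophenyl]ethan-1-one F1. Its sodium salt is alkylated with chloromethyl ether 6 as in step 4 to give the bromo-iodo diaryloxymethane F2. Zerovalent nickel, generated from NiCl2(PPh3)2, PPh3 and zinc dust in DMF at 60 °C, should then join the two carbon–halogen carbons in an intramolecular reductive Ullmann-type coupling to give 8.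

2. Step 6. Methanolysis of a formaldehyde acetal whose two oxygens both sit on electron-poor positions may be sluggish, and harder forcing may cleave the benzyl ether that is chelated to the acetyl group. The fallback makes the biaryl bond without a bridge; it sets out from 3 and 2 and returns at 10, so steps 4 to 7 fall away. Catechol 3 is benzylated twice (BnBr, K2CO3, DMF) to methyl 3,4-bis(benzyloxy)-5-bromobenzoate F3. Miyaura borylation (B2pin2, Pd(dppf)Cl2, KOAc, dioxane, 90 °C) gives the pinacol boronate F4. Suzuki–Miyaura coupling of F4 with 1-[4,6-bis(benzyloxy)-2-hydroxy-3-iodophenyl]ethan-1-one F1, made from 2 as described above (Pd(OAc)2, SPhos, K3PO4, toluene/H2O, 90 °C), should give 10 directly.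

3. Step 14. Facial selectivity may be poor on so large a substrate with a slowly rotating biaryl, a racemic background closure may already start under the amine of step 13, and the acid decarboxylation may erode the configuration through ring opening. The fallback closes the ring without stereocontrol and resolves; it sets out from 16 and 2 and returns at 20. Claisen–Schmidt condensation (KOH, EtOH/THF, rt) gives the plain 2'-hydroxychalcone F5. NaOAc in refluxing EtOH closes it to the racemic flavanone F6. Preparative HPLC on a polysaccharide chiral stationary phase separates the (2S) enantiomer 20, and the (2R) enantiomer is re-equilibrated through the chalcone with base and recycled.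

Further compounds
F1 | step 5 | 1-[4,6-bis(benzyloxy)-2-hydroxy-3-iodophenyl]ethan-1-one | CC(=O)c1c(O)c(I)c(OCc2ccccc2)cc1OCc1ccccc1
F2 | step 5 | methyl 4-{[2-acetyl-3,5-bis(benzyloxy)-6-iodophenoxy]methoxy}-3-(benzyloxy)-5-bromobenzoate | CC(=O)c1c(OCc2ccccc2)cc(OCc2ccccc2)c(I)c1OCOc1c(Br)cc(C(=O)OC)cc1OCc1ccccc1
F3 | step 6 | methyl 3,4-bis(benzyloxy)-5-bromobenzoate | COC(=O)c1cc(OCc2ccccc2)c(OCc2ccccc2)c(Br)c1
F4 | step 6 | methyl 3,4-bis(benzyloxy)-5-(4,4,5,5-tetramethyl-1,3,2-dioxaborolan-2-yl)benzoate | COC(=O)c1cc(OCc2ccccc2)c(OCc2ccccc2)c(c1)B1OC(C)(C)C(C)(C)O1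
F5 | step 14 | (2E)-1-[2,4-bis(benzyloxy)-6-hydroxyphenyl]-3-(3-{5,7-bis(benzyloxy)-2-[4-(benzyloxy)phenyl]-4-oxo-4H-chromen-8-yl}-4,5-bis(benzyloxy)phenyl)prop-2-en-1-one | O=C(/C=C/c1cc(OCc2ccccc2)c(OCc2ccccc2)c(c1)-c1c(OCc2ccccc2)cc(OCc2ccccc2)c2c(=O)cc(-c3ccc(OCc4ccccc4)cc3)oc12)c1c(O)cc(OCc2ccccc2)cc1OCc1ccccc1
F6 | step 14 | racemic 5,7-bis(benzyloxy)-2-(3-{5,7-bis(benzyloxy)-2-[4-(benzyloxy)phenyl]-4-oxo-4H-chromen-8-yl}-4,5-bis(benzyloxy)phenyl)-2,3-dihydro-4H-chromen-4-one | O=C1CC(c2cc(OCc3ccccc3)c(OCc3ccccc3)c(-c3c(OCc4ccccc4)cc(OCc4ccccc4)c4c(=O)cc(-c5ccc(OCc6ccccc6)cc5)oc34)c2)Oc2cc(OCc3ccccc3)cc(OCc3ccccc3)c21
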